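**Assumptions (one line each)**
- The target has no sp3 stereocentres, so "single enantiomer" is moot. The only stereochemical elements are the five E-trisubstituted alkenes of the all-E hexaprenyl chain, which come from purchased all-E hexaprenol and are never touched.
- All-E hexaprenol (C30) is assumed to be commercially available from isoprenoid suppliers.

**Retrosynthesis**
1. The target (a 2-hydroxy-3-methoxy-6-methyl-5-hexaprenyl-1,4-benzoquinone) comes from O-debenzylation of the benzyloxyquinone. That quinone comes from oxidation of the hydroquinone that carries the chain.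
2. The chain is installed by BF3-mediated Friedel–Crafts alkylation of a hydroquinone with all-E hexaprenol, at the only free ring carbon.
3. The hydroquinone comes from reduction of a p-quinone. That quinone comes from oxidative demethylation of a phenol that has a para-OMe.
4. The phenol comes from Baeyer–Villiger/Dakin oxidation of an O-benzyl benzaldehyde. That aldehyde comes from chelation-controlled selective ortho-demethylation of 2,3,4-trimethoxy-6-methylbenzaldehyde, which is made by Vilsmeier formylation of 3,4,5-trimethoxytoluene.
5. The benzene ring is already present in the starting material. The quinone ring is generated by oxidation at step 5 and regenerated at step 8. The ortho-carbonyl chelation at step 2 sets which oxygen becomes the free OH.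

**Route**

Step 1
Reactants: 1, 3,4,5-trimethoxytoluene
Product: 2, 2,3,4-trimethoxy-6-methylbenzaldehyde
Conditions: POCl3, DMF, 80 °C; then aq. NaOAc
Reagents that add atoms: DMF, CN(C)C=O (supplies the CHO carbon)
Why: Vilsmeier–Haack formylation; the two ring CH positions of 1 are equivalent by symmetry, so only one regioisomer forms, ortho to Me and OMe.

Step 2
Reactants: 2
Product: 3, 2-hydroxy-3,4-dimethoxy-6-methylbenzaldehyde
Conditions: BCl3 (1.1 equiv), CH2Cl2, −78 → 0 °C; aq. NaHCO3 quench
Reagents that add atoms: none
Why: BCl3 forms a six-membered chelate between the CHO oxygen and the ortho OMe oxygen, so only that methyl ether is cleaved (Lewis-acid chelation-controlled O-demethylation). This sets the future OH next to the carbonyl that will flank the methyl-bearing carbon.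

Step 3
Reactants: 3
Product: 4, 2-(benzyloxy)-3,4-dimethoxy-6-methylbenzaldehyde
Conditions: BnBr, K2CO3, DMF, 60 °C
Reagents that add atoms: benzyl bromide, BrCc1ccccc1
Why: Williamson O-benzylation masks the phenol so that it survives the later oxidations and the Lewis-acid coupling.

Step 4
Reactants: 4
Product: 5, 2-(benzyloxy)-3,4-dimethoxy-6-methylphenol
Conditions: mCPBA, NaHCO3, CH2Cl2, 0 °C → rt; then KOH, MeOH/H2O, rt
Reagents that add atoms: mCPBA, OOC(=O)c1cccc(Cl)c1 (supplies the phenolic O)
Why: Dakin-type Baeyer–Villiger oxidation; the electron-rich aryl group migrates to give the aryl formate, which methanolysis converts to the phenol, so the fourth contiguous oxygen is installed with no new stereocentre.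

Step 5
Reactants: 5
Product: 6, 2-(benzyloxy)-3-methoxy-6-methyl-1,4-benzoquinone
Conditions: PIFA, MeCN/H2O (3:1), 0 °C
Reagents that add atoms: water, O (supplies the new C=O oxygen; the para OMe leaves as MeOH)
Why: Hypervalent-iodine oxidative dearomatisation of a 4-methoxyphenol to the p-quinone; the Bn ether and remaining OMe are untouched, and the only free ring CH is left at the position that will receive the chain.

Step 6
Reactants: 6
Product: 7, 2-(benzyloxy)-3-methoxy-6-methylbenzene-1,4-diol
Conditions: Na2S2O4, THF/H2O, rt; use immediately under N2
Reagents that add atoms: none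
Why: Dithionite reduction of the quinone to the hydroquinone, which is the nucleophile needed for ortho-directed Friedel–Crafts alkylation.

Step 7
Reactants: 7, hydroquinone; 8, (2E,6E,10E,14E,18E)-hexaprenol
Product: 9, 2-(benzyloxy)-3-methoxy-6-methyl-5-[(all-E)-hexaprenyl]benzene-1,4-diol
Conditions: BF3·OEt2, 1,4-dioxane, 40 °C, dark, N2
Reagents that add atoms: none (BF3 is a catalyst/promoter; water is lost)
Why: BF3 ionises the allylic alcohol and the hydroquinone (activated by ortho-OH and para-OBn) attacks through the primary terminus at its only free carbon (Friedel–Crafts allylation); the E geometry is retained and no new stereocentre forms.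

Step 8
Reactants: 9
Product: 10, 2-(benzyloxy)-3-methoxy-6-methyl-5-[(all-E)-hexaprenyl]-1,4-benzoquinone
Conditions: Ag2O, anhydrous Na2SO4, Et2O, rt, dark
Reagents that add atoms: none
Why: Mild Ag(I) oxidation of the hydroquinone to the p-quinone leaves the polyene and the Bn ether untouched.

Step 9
Reactants: 10
Product: 11, 3-demethylubiquinone-6, the target
Conditions: BCl3 (1.2 equiv), pentamethylbenzene (3 equiv), CH2Cl2, −78 °C, 30 min; quench at −78 °C with MeOH/aq. NaHCO3
Reagents that add atoms: none (the benzyl cation is trapped by pentamethylbenzene and leaves)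
Why: BCl3 chelated to the adjacent C=O cleaves the benzyl ether much faster than the methyl ether (Lewis-acid debenzylation with a cation scavenger), freeing the OH without reducing the alkenes, which hydrogenolysis would.

**Compound list**
1 | 3,4,5-trimethoxytoluene | COc1cc(C)cc(OC)c1OC | starting material
2 | 2,3,4-trimethoxy-6-methylbenzaldehyde | COc1c(C=O)c(C)cc(OC)c1OC | intermediate
3 | 2-hydroxy-3,4-dimethoxy-6-methylbenzaldehyde | O=Cc1c(C)cc(OC)c(OC)c1O | intermediate
4 | 2-(benzyloxy)-3,4-dimethoxy-6-methylbenzaldehyde | O=Cc1c(C)cc(OC)c(OC)c1OCc1ccccc1 | intermediate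
5 | 2-(benzyloxy)-3,4-dimethoxy-6-methylphenol | Cc1cc(OC)c(OC)c(OCc2ccccc2)c1O | intermediate
6 | 2-(benzyloxy)-3-methoxy-6-methyl-1,4-benzoquinone | COC1=C(OCc2ccccc2)C(=O)C(C)=CC1=O | intermediate
7 | 2-(benzyloxy)-3-methoxy-6-methylbenzene-1,4-diol | COc1c(OCc2ccccc2)c(O)c(C)cc1O | intermediate
8 | (all-E)-hexaprenol | OC/C=C(\C)CC/C=C(\C)CC/C=C(\C)CC/C=C(\C)CC/C=C(\C)CCC=C(C)C | starting material
9 | 2-(benzyloxy)-3-methoxy-6-methyl-5-(all-E-hexaprenyl)benzene-1,4-diol | COc1c(OCc2ccccc2)c(O)c(C)c(C/C=C(\C)CC/C=C(\C)CC/C=C(\C)CC/C=C(\C)CC/C=C(\C)CCC=C(C)C)c1O | intermediate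
10 | 2-(benzyloxy)-3-methoxy-6-methyl-5-(all-E-hexaprenyl)-1,4-benzoquinone | COC1=C(OCc2ccccc2)C(=O)C(C)=C(C/C=C(\C)CC/C=C(\C)CC/C=C(\C)CC/C=C(\C)CC/C=C(\C)CCC=C(C)C)C1=O | intermediate
11 | 3-demethylubiquinone-6 (C38H56O4) | COC1=C(O)C(=O)C(C)=C(C/C=C(\C)CC/C=C(\C)CC/C=C(\C)CC/C=C(\C)CC/C=C(\C)CCC=C(C)C)C1=O | target

**Totals:** 9 steps; longest linear sequence 9 steps (from 1; hexaprenol is purchased).

**Three steps most likely to fail**
1. **Step 7 (Friedel–Crafts prenylation).** It may give moderate yield, O-alkylation, or partial cation cyclisation or isomerisation of the polyprenyl chain.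
   - Fallback: change the bond-forming strategy. Make the bis-MOM ether of 7, do ortho-lithiation (s-BuLi/TMEDA), then CuI-mediated SN2 coupling with hexaprenyl bromide (from 8 and PBr3). Remove the MOM groups and oxidise to the quinone.
2. **Step 9 (BCl3 debenzylation on a polyene quinone).** Lewis-acid attack on the trisubstituted alkenes, or competing demethylation of the OMe, could occur.
   - Fallback: use an O-allyl instead of O-benzyl protecting group from step 3 onward. Remove it at the hydroquinone stage with Pd(PPh3)4/morpholine. Then oxidise the resulting 1,2,4-triol with Ag2O, which gives the hydroxy-p-quinone directly.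
3. **Step 2 (regioselective mono-demethylation).** BCl3 might also cleave the 4-OMe or over-demethylate.
   - Fallback: abandon the early differentiation. Use commercial CoQ6 (or CoQ0 carried through steps 7–8) and perform a late-stage BCl3 mono-demethylation. Separate the two regioisomeric hydroxyquinones by HPLC and identify the correct one by HMBC correlation of the remaining OMe and the ring methyl to their neighbouring carbonyls.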